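**Strategy.** The route is cut at C3–C4 and C7–C8 (numbering below). The six-membered ring C3–C4–C5–C6–C7–C8 shares the C3–C8 bond with the seven-membered ring C1–C2–C3–C8–C9–C10–C11, and a ketone at C2 makes C3=C8 a dienophile. One catalytic enantioselective Diels–Alder reaction joins achiral 2,2,5-trimethylcyclohept-4-ene-1,3-dione (quaternary C1) with (E)-2-silyloxypenta-1,3-diene, closing that ring and setting C3, C4 and C8. The adduct is advanced by C7-enolate displacement of a C2 sulfonate (cyclobutane), an epoxide-derived trans-diol at C10/C11, C10-hydroxyl-directed oxidation of the cis methyl on C1, and a two-stage tris-angeloylation.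

Key step: step 6

**Remarks**
- Numbering used in all names: C1 is the quaternary carbon (CH3 and CH2O in the target). C2, C3, C8 and C7 form the cyclobutane (C2 on C1, C8 methylated). C4(CH3)–C5–C6(=O) joins C3 to C7, and C9–C10(O)–C11(O) joins C8 to C1. C12 is the oxygenated carbon on C1, C13 the methyl on C1, C14 the methyl on C4, C15 the methyl on C8.
- Faces: β is the face of ring C1–C2–C3–C8–C9–C10–C11 that carries C3–H and C15; α is the face that carries C4 and C7.
- The quaternary carbon between the carbonyls and the seven-membered ring twist the two C=O groups away from each other, so the 1,3-dione is a poor chelating ligand. A one-point-binding boron Lewis acid and an acid-stable triisopropylsilyl enol ether are therefore used.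
- Assumption: the (R)-catalyst in step 6 is assigned from the accepted binding model for enones (contact of the α-C–H with the catalyst oxygen). The antipodal catalyst is equally available, so the sense can be matched without changing the route.
- Assumption: angelic anhydride is used as a purchased reagent for the two accessible hydroxyls; angelic acid is the numbered starting material for the last, hindered ester.

**Step 1**
Reactants: 1 cycloheptane-1,3-dione
Product: 3 2,2-dimethylcycloheptane-1,3-dione, via 2-methylcycloheptane-1,3-dione 2 (not isolated)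
Conditions: MeI (4 equiv), K2CO3, acetone, reflux
Reagents that add atoms: iodomethane CI
Why: Twofold C-methylation of the 1,3-diketone enolate (enolate alkylation), which stops at the quaternary C1 because no acidic hydrogen remains between the carbonyls.

**Step 2**
Reactants: 3 2,2-dimethylcycloheptane-1,3-dione
Product: 4 2,2-dimethylcyclohept-4-ene-1,3-dione
Conditions: 2-iodoxybenzoic acid (IBX, 1.2 equiv), DMSO, 65 °C
Reagents that add atoms: none
Why: Dehydrogenation of a ketone with hypervalent iodine (IBX oxidation via the enol), made unambiguous by the symmetry of 3 and limited to one enone by the amount of oxidant.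

**Step 3**
Reactants: 4 2,2-dimethylcyclohept-4-ene-1,3-dione
Product: 5 (±)-2,2,5-trimethyl-3-(trimethylsilyloxy)cyclohept-3-en-1-one
Conditions: CuI, MeLi (2 equiv), Et2O, 0 °C; then 4, TMSCl, THF, −78 °C
Reagents that add atoms: lithium dimethylcuprate [Li+].C[Cu-]C; chlorotrimethylsilane C[Si](C)(C)Cl
Why: Conjugate addition of a Gilman cuprate with chlorosilane trapping puts the methyl group on the β-carbon (the future C8) and fixes the enolate as a regio-defined silyl enol ether; the new stereocentre is racemic and is removed in step 4.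

**Step 4**
Reactants: 5 (±)-2,2,5-trimethyl-3-(trimethylsilyloxy)cyclohept-3-en-1-one
Product: 6 2,2,5-trimethylcyclohept-4-ene-1,3-dione
Conditions: Pd(OAc)2 (10 mol%), O2 (1 atm), DMSO, 25 °C
Reagents that add atoms: none
Why: Saegusa–Ito oxidation: the palladium enolate formed from the silyl enol ether undergoes β-hydride elimination toward the methyl-bearing carbon and regenerates the enone, now β-methylated.

**Step 5**
Reactants: 7 (E)-pent-3-en-2-one
Product: 8 (E)-2-(triisopropylsilyloxy)penta-1,3-diene
Conditions: i-Pr3SiOTf, Et3N, Et2O, 0 °C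
Reagents that add atoms: triisopropylsilyl trifluoromethanesulfonate CC(C)[Si](C(C)C)(C(C)C)OS(=O)(=O)C(F)(F)F
Why: Soft enolisation and O-silylation of the methyl ketone on its CH3 side gives the cross-conjugated 2-silyloxydiene without touching the E alkene.

**Step 6**
Reactants: 6 2,2,5-trimethylcyclohept-4-ene-1,3-dione; 8 (E)-2-(triisopropylsilyloxy)penta-1,3-diene
Product: 9 cis-fused Diels–Alder adduct (C2 and C11 ketones with C5=C6 silyl enol ether)
Conditions: (R)-3,3-diphenyl-1-(2-methylphenyl)tetrahydro-1H,3H-pyrrolo[1,2-c][1,3,2]oxazaborole (20 mol%), Tf2NH (18 mol%), CH2Cl2, −40 → −10 °C; Et3N quench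
Reagents that add atoms: none
Why: Proposed new method: the protonated oxazaborolidine binds the C2 carbonyl of 6 at the lone pair syn to C3–H (the other is blocked by the quaternary C1), lowers the LUMO of the C3=C8 enone and lets the diene add in a concerted, asynchronous [4+2] in which the CH2 terminus C7 bonds to the β-carbon C8 ahead of C4–C3; the closest known reaction type is the oxazaborolidinium-catalysed Diels–Alder reaction of cyclic enones with 2-silyloxydienes, not yet shown for a β,β-disubstituted enone that creates a quaternary centre, whereas the racemic Lewis-acid version with 3-methylcycloalkenones is known. Ring C3–C4–C5–C6–C7–C8 closes by suprafacial cycloaddition across the existing C3–C8 bond. C3 and C8 are set by the catalyst, which shields one face of the bound enone so that the diene adds to the Re face of both carbons, their cis relation being fixed by the ring alkene, and C4 is set by endo orientation of the C2 carbonyl toward the E diene, which places C14 cis to C2. Regioselectivity follows from the matched donor effects of the 2-silyloxy and 4-methyl groups of the diene, and site selectivity from the single C=C of 6. The step needs reactivity at a hindered dienophile and face selectivity, which the substrate supports by offering one accessible lone pair, an α-C–H for the organising contact with the catalyst and no enolisable position between the carbonyls.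

**Step 7**
Reactants: 9 cis-fused Diels–Alder adduct
Product: 11 C11 enol triflate (C10=C11–OTf), via potassium enolate 10 (not isolated)
Conditions: KN(SiMe3)2, THF, −78 °C; then PhNTf2, −78 → 0 °C
Reagents that add atoms: N-phenylbis(trifluoromethanesulfonimide) O=S(=O)(N(c1ccccc1)S(=O)(=O)C(F)(F)F)C(F)(F)F
Why: Kinetic deprotonation next to C11 can only occur at C10 (C1 is quaternary and the tertiary C3–H beside C2 is shielded), and O-triflation of the enolate removes the base-sensitive 1,3-dione while marking C10=C11.

**Step 8**
Reactants: 11 C11 enol triflate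
Product: 12 C10=C11 alkene with C2 ketone
Conditions: Pd(OAc)2 (5 mol%), PPh3 (10 mol%), HCO2H, Bu3N, DMF, 60 °C
Reagents that add atoms: none
Why: Palladium-catalysed reduction of an enol triflate by formate (oxidative addition, decarboxylation of the palladium formate, reductive elimination) replaces the triflate by hydrogen and leaves ketone and silyl enol ether untouched.

**Step 9**
Reactants: 12 C10=C11 alkene with C2 ketone
Product: 14 C2β-hydroxy C6-ketone, via silyl enol ether alcohol 13 (not isolated)
Conditions: Li, NH3(l)/THF, t-BuOH, −78 °C; NH4Cl; then 48% aq. HF, MeCN, 0 °C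
Reagents that add atoms: none
Why: Dissolving-metal reduction of the hindered C2 ketone proceeds through a ketyl that pyramidalises before protonation and so gives the more stable alcohol, C2–OH β with H over the six-membered ring (the outcome known for hindered cyclic ketones, where hydrides give the other epimer), after which aqueous HF hydrolyses the silyl enol ether to the C6 ketone.

**Step 10**
Reactants: 14 C2β-hydroxy C6-ketone
Product: 15 10β,11β-epoxy C2β-alcohol
Conditions: dimethyldioxirane, acetone, 0 °C
Reagents that add atoms: dimethyldioxirane CC1(C)OO1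
Why: Epoxidation with a dioxirane (concerted oxygen transfer) is run before ring closure because the cis-fused bicycle still differentiates the alkene faces: in the chair cycloheptene C2, C3 and C8 lie under the α face and the C7 methylene blocks it, so oxygen should add to the β face and set C10 and C11.

**Step 11**
Reactants: 15 10β,11β-epoxy C2β-alcohol
Product: 16 C2β methanesulfonate
Conditions: MsCl, Et3N, CH2Cl2, −20 → 0 °C
Reagents that add atoms: methanesulfonyl chloride CS(=O)(=O)Cl
Why: Mesylation through sulfene tolerates the hindered secondary hydroxyl and converts C2–O, with retention, into the leaving group that is antiperiplanar to the C3–C8 bond.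

**Step 12**
Reactants: 16 C2β methanesulfonate
Product: 17 tricyclic 10β,11β-epoxy ketone
Conditions: KOt-Bu, t-BuOH/THF, 25 → 50 °C
Reagents that add atoms: none
Why: Intramolecular alkylation of a ketone enolate by a δ-sulfonate (4-exo-tet, the reaction type used for bicyclo[3.1.1]heptanones) forms C2–C7 with inversion at C2; under equilibrating conditions only the C7 enolate reaches the backside of the C2–O bond, the new C7 centre is fixed by the bridged ring, and elimination has no antiperiplanar hydrogen.

**Step 13**
Reactants: 17 tricyclic 10β,11β-epoxy ketone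
Product: 18 tricyclic 10α,11β-diol ketone
Conditions: HClO4 (5 mol%), THF/H2O, 40 °C
Reagents that add atoms: water O
Why: Acid-catalysed epoxide hydrolysis of borderline SN2 type: water attacks C10 with inversion because C11 is neopentyl, giving C10–OH α and leaving C11–O β.

**Step 14**
Reactants: 18 tricyclic 10α,11β-diol ketone
Product: 19 C6 ethylene ketal of the diol
Conditions: ethylene glycol (10 equiv), pyridinium p-toluenesulfonate, benzene, reflux (Dean–Stark)
Reagents that add atoms: ethane-1,2-diol OCCO
Why: Acid-catalysed ketalisation protects the C6 ketone from the hydrosilane and the metal hydrides of step 15 and is removed in the acidic work-up of step 16.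

**Step 15**
Reactants: 19 C6 ethylene ketal of the diol
Product: 21 oxasilinane (O10–SiEt2–C12), via bis(diethylsilyl) ether 20 (not isolated)
Conditions: Et2SiH2 (5 equiv), [Ir(cod)OMe]2 (0.5 mol%), THF, 25 → 50 °C; evaporation; then [Rh(coe)2Cl]2 (2 mol%), Xantphos (4.5 mol%), norbornene, THF, 100 °C
Reagents that add atoms: diethylsilane CC[SiH2]CC
Why: Hydroxyl-directed C–H silylation: dehydrogenative Si–O coupling gives the hydrosilyl ethers, and the rhodium/Xantphos catalyst, which is selective for primary C–H bonds δ to oxygen, closes a six-membered oxasilinane that from O10 (α) can only reach C12, the methyl held syn-1,3 to it on the bridge, which sets the configuration of C1.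

**Step 16**
Reactants: 21 oxasilinane
Product: 23 triol ketone, via triol ketal 22 (not isolated)
Conditions: 30% H2O2, KHCO3, KF, THF/MeOH, 50 °C; Na2S2O3; then 1 M HCl, THF, 25 °C
Reagents that add atoms: hydrogen peroxide OO; water O
Why: Tamao–Fleming oxidation turns the C12–Si bond into C12–OH and frees O10 and O11, and aqueous acid then hydrolyses the dioxolane to return the C6 ketone.

**Step 17**
Reactants: 23 triol ketone
Product: 24 10,12-bis-angelate (C11β–OH free)
Conditions: angelic anhydride (2.4 equiv), Cs2CO3 (3 equiv), MeCN, 0 → 25 °C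
Reagents that add atoms: angelic anhydride C/C=C(/C)C(=O)OC(=O)/C(C)=C\C
Why: Carbonate-mediated O-acylation by a symmetric anhydride, run without a nucleophilic catalyst so that the Z alkenes cannot isomerise by conjugate addition–elimination, should esterify the primary C12 hydroxyl and the C10 hydroxyl next to the C9 methylene while the C11 hydroxyl beside quaternary C1 lags; any triester formed at this stage is already 27.

**Step 18**
Reactants: 24 10,12-bis-angelate; 25 angelic acid
Product: 27 CNP0214984.1, via mixed anhydride 26 (not isolated)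
Conditions: 25 (3 equiv), 2,4,6-trichlorobenzoyl chloride, Et3N, toluene, 25 °C; then 24, toluene, 80 °C
Reagents that add atoms: none
Why: Yamaguchi-type esterification: the mixed 2,4,6-trichlorobenzoic anhydride of angelic acid acylates the remaining neopentyl C11 hydroxyl on heating without a nucleophilic catalyst, conditions chosen because they keep the Z alkenes from isomerising to tiglates.

**Compound list**
1 | cycloheptane-1,3-dione | O=C1CCCCC(=O)C1 | starting material
2 | 2-methylcycloheptane-1,3-dione | CC1C(=O)CCCCC1=O | intermediate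
3 | 2,2-dimethylcycloheptane-1,3-dione | CC1(C)C(=O)CCCCC1=O | intermediate
4 | 2,2-dimethylcyclohept-4-ene-1,3-dione | CC1(C)C(=O)C=CCCC1=O | intermediate
5 | (±)-2,2,5-trimethyl-3-(trimethylsilyloxy)cyclohept-3-en-1-one (racemic at the methyl-bearing carbon) | CC1CCC(=O)C(C)(C)C(O[Si](C)(C)C)=C1 | intermediate
6 | 2,2,5-trimethylcyclohept-4-ene-1,3-dione (C1 = CMe2, C2 = enone C=O, C3=C8 with C15 on C8, C11 = second C=O; achiral) | CC1=CC(=O)C(C)(C)C(=O)CC1 | intermediate
7 | (E)-pent-3-en-2-one | C/C=C/C(C)=O | starting material
8 | (E)-2-(triisopropylsilyloxy)penta-1,3-diene | C/C=C/C(=C)O[Si](C(C)C)(C(C)C)C(C)C | intermediate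
9 | cis-fused adduct: ring C1(CH3)2–C2(=O)–C3H–C8(CH3)–C9H2–C10H2–C11(=O) fused at C3–C8 to ring C3–C4H(CH3)–C5H=C6(OSi(i-Pr)3)–C7H2–C8; C3–H and C15 β, C14 cis to C2 (3R,4R,8S in the route numbering) | CC1(C)C(=O)[C@@H]2[C@H](C)C=C(O[Si](C(C)C)(C(C)C)C(C)C)C[C@]2(C)CCC1=O | intermediate
10 | potassium enolate of 9 (O–C11=C10); stereocentres as in 9 | CC1(C)C(=O)[C@@H]2[C@H](C)C=C(O[Si](C(C)C)(C(C)C)C(C)C)C[C@]2(C)CC=C1[O-].[K+] | intermediate
11 | C11 enol triflate of 9 (C10=C11–OSO2CF3); stereocentres as in 9 | CC1(C)C(=O)[C@@H]2[C@H](C)C=C(O[Si](C(C)C)(C(C)C)C(C)C)C[C@]2(C)CC=C1OS(=O)(=O)C(F)(F)F | intermediate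
12 | C10=C11 alkene with C2 ketone and C5=C6 silyl enol ether; stereocentres as in 9 | CC1(C)C(=O)[C@@H]2[C@H](C)C=C(O[Si](C(C)C)(C(C)C)C(C)C)C[C@]2(C)CC=C1 | intermediate
13 | C2 alcohol of 12, C2–OH β (cis to C3–H) | CC1(C)[C@@H](O)[C@@H]2[C@H](C)C=C(O[Si](C(C)C)(C(C)C)C(C)C)C[C@]2(C)CC=C1 | intermediate
14 | hydroxy ketone: C2–OH β, C6 ketone, C10=C11 alkene | CC1(C)[C@@H](O)[C@@H]2[C@H](C)CC(=O)C[C@]2(C)CC=C1 | intermediate
15 | 10β,11β-epoxide of 14 (epoxide oxygen on the β face), C2–OH β | CC1(C)[C@@H](O)[C@@H]2[C@H](C)CC(=O)C[C@]2(C)C[C@H]3O[C@H]31 | intermediate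
16 | C2β methanesulfonate of 15 | CC1(C)[C@@H](OS(C)(=O)=O)[C@@H]2[C@H](C)CC(=O)C[C@]2(C)C[C@H]3O[C@H]31 | intermediate
17 | tricyclic epoxy ketone: cyclobutane C2–C3–C8–C7 (C2–H β, C7 on the α face), 10β,11β-epoxide, C6 ketone, C1(CH3)2 | CC1(C)[C@H]2[C@@H]3[C@H](C)CC(=O)[C@H]2[C@]3(C)C[C@H]4O[C@H]41 | intermediate
18 | tricyclic diol ketone: C10–OH α, C11–OH β, C6 ketone | CC1(C)[C@H]2[C@@H]3[C@H](C)CC(=O)[C@H]2[C@]3(C)C[C@H](O)[C@H]1O | intermediate
19 | C6 ethylene ketal (1,3-dioxolane) of 18 | CC1(C)[C@H]2[C@@H]3[C@H](C)CC4(OCCO4)[C@H]2[C@]3(C)C[C@H](O)[C@H]1O | intermediate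
20 | 10α,11β-bis(diethylsilyloxy) derivative of 19 | CC1(C)[C@H]2[C@@H]3[C@H](C)CC4(OCCO4)[C@H]2[C@]3(C)C[C@H](O[SiH](CC)CC)[C@H]1O[SiH](CC)CC | intermediate
21 | oxasilinane: ring O10–SiEt2–C12–C1–C11–C10 (C12 α on C1, C13 β), C11β–OSiHEt2, C6 ketal | CC[Si]5(CC)C[C@]1(C)[C@H]2[C@@H]3[C@H](C)CC4(OCCO4)[C@H]2[C@]3(C)C[C@H](O5)[C@H]1O[SiH](CC)CC | intermediate
22 | triol ketal: C10–OH α, C11–OH β, C12–OH (CH2OH α on C1), C6 ketal | OC[C@]1(C)[C@H]2[C@@H]3[C@H](C)CC4(OCCO4)[C@H]2[C@]3(C)C[C@H](O)[C@H]1O | intermediate
23 | triol ketone: as 22 with the C6 ketone free | OC[C@]1(C)[C@H]2[C@@H]3[C@H](C)CC(=O)[C@H]2[C@]3(C)C[C@H](O)[C@H]1O | intermediate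
24 | 10,12-bis-angelate of 23: angelates at O10 (α) and O12, C11–OH β free | C/C=C(/C)C(=O)OC[C@]1(C)[C@H]2[C@@H]3[C@H](C)CC(=O)[C@H]2[C@]3(C)C[C@H](OC(=O)/C(C)=C\C)[C@H]1O | intermediate
25 | (Z)-2-methylbut-2-enoic acid (angelic acid) | C/C=C(/C)C(O)=O | starting material
26 | (Z)-2-methylbut-2-enoic 2,4,6-trichlorobenzoic anhydride | C/C=C(/C)C(=O)OC(=O)c1c(Cl)cc(Cl)cc1Cl | intermediate
27 | CNP0214984.1: tris-angelate of 23 at O10 (α), O11 (β) and O12 | C/C=C(/C)C(=O)OC[C@]1(C)[C@H]2[C@@H]3[C@H](C)CC(=O)[C@H]2[C@]3(C)C[C@H](OC(=O)/C(C)=C\C)[C@H]1OC(=O)/C(C)=C\C | target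

**Step count.** Total: 18 steps. Longest linear sequence: 17 steps (steps 1–4 and 6–18, from cycloheptane-1,3-dione).

**Steps most likely to fail**

1. Step 6 (proposed new method). The β,β-disubstituted enone may not turn over on the chiral boron catalyst (silyl transfer from the diene to the catalyst, or a Mukaiyama–Michael adduct that does not close), or the two faces may be poorly discriminated. The fallback uses known chemistry and sets out from 6 and 8. The cycloaddition is run without asymmetric induction under the mixed Lewis acid AlBr3/AlMe3 (about 10:1) in toluene/CH2Cl2 at −5 °C, conditions established for 3-methylcycloalkenones and hindered 2-silyloxydienes, to give the racemic adduct F1. The enantiomers are then separated by preparative HPLC on an amylose tris(3,5-dimethylphenylcarbamate) phase, and the route is rejoined at 9.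

2. Step 12. Ring closure at the neopentyl carbon C2 may be slower than intermolecular aldol condensation through the more accessible C5 enolate, or than loss of the sulfonate. The fallback sets out from 15 and blocks C5 so that a single enolate can be formed irreversibly and forced. Tert-butoxybis(dimethylamino)methane in toluene at 80 °C gives the 5-(dimethylaminomethylidene) ketone F2. Mesylation as in step 11 gives the mesylate F3. KN(SiMe3)2 in THF/DMPU, −78 → 40 °C, deprotonates only at C7 and closes the cyclobutane to the blocked tricycle F4. 2 M NaOH in EtOH at 60 °C then removes the aminomethylidene group, and the route is rejoined at 17.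

3. Step 15. The rhodium silyl hydride may fail to insert into the C12–H bond, because the vicinal silyl ethers redistribute or because the C11 silyl ether reacts at the nearer C13–H. The fallback replaces metal-catalysed silylation by alkoxy-radical hydrogen transfer and sets out from 19. Ac2O, DMAP and pyridine give the diacetate F5. K2CO3 in MeOH at 0 °C cleaves the less hindered C10 acetate to the C11 monoacetate F6. PhI(OAc)2 and I2 in cyclohexane under visible light (hypoiodite reaction) generate the C10 alkoxy radical, which abstracts hydrogen from the syn-1,3 methyl C12 and closes the C10–O–C12 tetrahydrofuran F7. RuCl3 (cat.) with NaIO4 oxidises the ether CH2 to the γ-lactone F8. LiAlH4 in THF reduces lactone and acetate, and the route is rejoined at 22, which the acid stage of step 16 converts into 23.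

**Further compounds**
F1 | step 6 | racemic Diels–Alder adduct (9 and its mirror image, 1:1) | CC1(C)C(=O)[C@@H]2[C@H](C)C=C(O[Si](C(C)C)(C(C)C)C(C)C)C[C@]2(C)CCC1=O.CC1(C)C(=O)[C@H]2[C@@H](C)C=C(O[Si](C(C)C)(C(C)C)C(C)C)C[C@@]2(C)CCC1=O
F2 | step 12 | (E)-5-(dimethylaminomethylidene) derivative of 15 | CC1(C)[C@@H](O)[C@@H]2[C@H](C)/C(=C\N(C)C)C(=O)C[C@]2(C)C[C@H]3O[C@H]31
F3 | step 12 | C2β methanesulfonate of F2 | CC1(C)[C@@H](OS(C)(=O)=O)[C@@H]2[C@H](C)/C(=C\N(C)C)C(=O)C[C@]2(C)C[C@H]3O[C@H]31
F4 | step 12 | (E)-5-(dimethylaminomethylidene) derivative of 17 | CC1(C)[C@H]2[C@@H]3[C@H](C)/C(=C\N(C)C)C(=O)[C@H]2[C@]3(C)C[C@H]4O[C@H]41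
F5 | step 15 | 10α,11β-diacetate of 19 | CC1(C)[C@H]2[C@@H]3[C@H](C)CC4(OCCO4)[C@H]2[C@]3(C)C[C@H](OC(C)=O)[C@H]1OC(C)=O
F6 | step 15 | 11β-monoacetate of 19 (C10–OH α free) | CC1(C)[C@H]2[C@@H]3[C@H](C)CC4(OCCO4)[C@H]2[C@]3(C)C[C@H](O)[C@H]1OC(C)=O
F7 | step 15 | C10–O–C12 cyclic ether (tetrahydrofuran) of F6 | C5[C@]1(C)[C@H]2[C@@H]3[C@H](C)CC4(OCCO4)[C@H]2[C@]3(C)C[C@H](O5)[C@H]1OC(C)=O
F8 | step 15 | γ-lactone of F7 (C12 = C=O) | O=C5[C@]1(C)[C@H]2[C@@H]3[C@H](C)CC4(OCCO4)[C@H]2[C@]3(C)C[C@H](O5)[C@H]1OC(C)=O
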